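Per hour is the unit of the quantity I carry through this flask: the loss constant, the fraction of free starting material that goes each hour with reagent held at its charge (a pseudo-first-order constant).

| flask | starting material | reagent | remark | time |
|---|---|---|---|---|
| violet | 30 mM | 40 mM | run made earlier |  |
| Thursday's | 20 mM | 40.0 mM |  | 4.0 h |
| Friday's | 20 mM | 80.0 mM |  | 4.0 h |

violet run (percent of the starting material charged)

| time / min | target / % | over-reaction product / % | intermediate / % | starting material / % |
|---|---|---|---|---|
| 4.00 | 0 | 1.0 | 1.2 | 97.5 |
| 6.00 | 0.4 | 0.5 | 3.9 | 95.8 |
| 8.00 | 1.1 | 1.0 | 4.5 | 95.5 |
| 15.0 | 2.0 | 0 | 5.9 | 92.8 |
| 20.0 | 2.5 | 0.6 | 6.8 | 88.2 |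
| 30.0 | 5.5 | 0.8 | 9.9 | 85.5 |
| 50.0 | 10.7 | 0.2 | 8.7 | 76.2 |

(each reading ± 1 percentage point)

- which of these there is most of at the end, counted by the starting material in it, Thursday's (target / starting material / intermediate / over-reaction product)
- which of these there is most of at the end, counted by the starting material in it, Friday's (target / starting material / intermediate / over-reaction product)
- amount of the one of these that there is most of at the end, in percent of the starting material charged, Thursday's
- amount of the one of these that there is most of at the end, in percent of the starting material charged, Friday's

- percentages count the starting material that a species holds: one idle adduct counts as two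
- target is meant together with its idle adduct
- steps thought possible: starting material + reagent <-> intermediate; target -> over-reaction product; starting material + target <-> idle adduct; intermediate <-> target + by-product
- in an amount of target, one idle adduct counts as one target

I reach it by two ways from the last violet reading. The first reads the starting material column, which has lost 23.8 %:

0.326 h⁻¹, the loss constant at 40 mM reagent.

The second adds up what has appeared in the target, over-reaction product and intermediate columns, 19.6 %:

0.262 h⁻¹.

They part by 4.2 percentage points, with a scatter of 1 point on each reading. The steps offer a place for this: an idle adduct holds a starting material that no column shows, so the second way can undercount what has left the free starting material. Free starting material is the column I mean to forecast, so I keep the first way. For [starting material] after 4.0 h, I reckon: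

Thursday's: 27.1 %

Friday's, with doubled reagent: 7.36 %

The constant holds reagent at its charge while the flask consumes it, so I read both figures as low.

The forecast says target at 47 % for Thursday's flask and target at 62 % for Friday's. It calls Thursday's flask “a close call”, with starting material near 40 %, where my figure is 27.1 %.

Thursday's flask ends with most starting material, 39.6 %, and target stands at 29.9 %. Friday's flask ends with most target, 38.2 %.

    starting material + reagent ⇌ intermediate (K = 18.0 L mol⁻¹, k = 8.00 L mol⁻¹ h⁻¹)
    target → over-reaction product (k = 0.300 h⁻¹)
    starting material + target ⇌ idle adduct, settled at all times (K = 45.0 L mol⁻¹)
    intermediate ⇌ target + by-product (K = 0.0780 M, k = 1.70 h⁻¹)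

The loss constant gave 27.1 % and 7.36 %, and the flasks hold more, 39.6 % on Thursday's and 19.6 % on Friday's. The two flasks differ in their charge of reagent, and that difference is the main reason for the gap in target between them: Friday's flask holds 38.2 % target, and the same flask with Thursday's reagent holds 29.9 %, a gap of 8.3 points.

Thursday's flask read after 1.0 h is the second case: the loss constant gives 72.2 % starting material, and the computed value is 72.9 %.

Readings and results stem from a simulated flask for substances that don't exist, noise included.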